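## Retrosynthetic overview

1. Target 25 comes from the glaucolide-type lactone 22 (C6–H butenolide, 4,5-epoxide, C1 ketone) in one cascade: vinylogous E1cB epoxide opening (C5=C6), transannular C4–O to C1 hemiketal, dehydration. The oxygen bridge is the last ring.
2. 22 comes from the acyclic epoxy aldehyde / alkenyl iodide 20 by C6–C7 closure of the ten-membered ring (NiCl2/CrCl2); the C6 alkoxide closes the lactone in the same flask. Carbocycle first, lactone second.
3. 20 comes from ynoate 13: iodide/formaldehyde halo-aldol (C7–I and C13), two acylations, Sharpless epoxidation (C4), oxidation.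
4. 13 comes from aldehyde 11 and methyl propiolate (C8); 11 comes from diketone 7 and silyl ketene thioacetal 9 by a copper–bis(oxazoline) aldol (C10).
5. 7 comes from 3,3-dimethoxybutan-2-one and the prenol-derived allylic bromide 4.

Assumption: where a chiral ligand, catalyst or tartrate is named, the antipode meant is the one that gives the configuration written in the product SMILES; C6 in 21 and 22 is carried as an epimer mixture because step 15 destroys it.

Atom labels C1–C15 in the text are germacrane positions (C6–C7 is the ring-closing bond, C12 the lactone carbonyl, C13 the CH2OAc carbon).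

## Route

Step 1
Reactants: 1 3-methylbut-2-en-1-ol (prenol)
Product: 2 tert-butyl[(3-methylbut-2-en-1-yl)oxy]diphenylsilane
Conditions: TBDPSCl, imidazole, CH2Cl2, 0 °C to rt
Reagents that add atoms: tert-butyl(chloro)diphenylsilane, CC(C)(C)[Si](Cl)(c1ccccc1)c1ccccc1
Why: Standard silylation of the primary alcohol; the tert-butyldiphenylsilyl ether is chosen because it must survive the aqueous acid of step 4 and the MgI2 of step 9.

Step 2
Reactants: 2 prenyl silyl ether
Product: 3 (2E)-4-[(tert-butyldiphenylsilyl)oxy]-2-methylbut-2-en-1-ol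
Conditions: SeO2 (cat.), tBuOOH, salicylic acid (cat.), CH2Cl2, rt
Reagents that add atoms: tert-butyl hydroperoxide, CC(C)(C)OO
Why: Riley–Sharpless allylic oxidation (ene reaction, then [2,3]-shift of the allylseleninic acid) oxidises only the methyl group trans to the chain, so the E trisubstituted alkene that becomes C4=C5 is fixed here.

Step 3
Reactants: 3 E-allylic alcohol
Product: 4 {[(2E)-4-bromo-3-methylbut-2-en-1-yl]oxy}(tert-butyl)diphenylsilane
Conditions: CBr4, PPh3, CH2Cl2, 0 °C
Reagents that add atoms: carbon tetrabromide, BrC(Br)(Br)Br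
Why: Appel bromination of the primary allylic alcohol goes by SN2 at carbon without allylic shift, so the E alkene is kept.

Step 4
Reactants: 5 3,3-dimethoxybutan-2-one; 4 E-allylic bromide
Product: 7 (6E)-8-[(tert-butyldiphenylsilyl)oxy]-6-methyloct-6-ene-2,3-dione, via alkylated dimethyl ketal 6 (not isolated)
Conditions: LiN(iPr)2, THF, −78 °C; then 4, DMPU, −78 to −20 °C; then 2 M HCl (aq), rt
Reagents that add atoms: water, O
Why: Kinetic lithium enolate alkylation at the only enolisable methyl of the mono-protected diketone with a primary allylic bromide (SN2), followed by acid hydrolysis of the α-keto ketal in the work-up to unveil the 1,2-diketone.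

Step 5
Reactants: 8 S-ethyl ethanethioate
Product: 9 {[1-(ethylsulfanyl)ethenyl]oxy}trimethylsilane
Conditions: LiN(iPr)2, THF, −78 °C; Me3SiCl
Reagents that add atoms: chlorotrimethylsilane, C[Si](C)(C)Cl
Why: O-silylation of the thioester lithium enolate gives the silyl ketene thioacetal needed as the nucleophile of step 6.

Step 6
Reactants: 7 1,2-diketone; 9 silyl ketene thioacetal
Product: 10 S-ethyl (3S,7E)-9-[(tert-butyldiphenylsilyl)oxy]-3,7-dimethyl-4-oxo-3-[(trimethylsilyl)oxy]non-7-enethioate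
Conditions: [Cu((S,S)-tBu-box)](OTf)2 (10 mol %), THF, −78 °C
Reagents that add atoms: none
Why: Evans copper–bis(oxazoline) Mukaiyama aldol to a chelating 1,2-dicarbonyl: the diketone binds the metal through both oxygens and the ketene acetal adds to the less hindered methyl-ketone carbonyl on the face left open by the tert-butyl groups, which sets the tertiary carbinol (3S, the later C10) under catalyst control with silyl transfer to oxygen.

Step 7
Reactants: 10 thioester
Product: 11 (3S,7E)-9-[(tert-butyldiphenylsilyl)oxy]-3,7-dimethyl-4-oxo-3-[(trimethylsilyl)oxy]non-7-enal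
Conditions: Et3SiH, Pd/C (10 %), acetone, rt
Reagents that add atoms: none
Why: Fukuyama reduction (palladium insertion into the C–S bond, hydride transfer from the silane) turns the thioester into the aldehyde without touching the ketone, the alkene or the silyl ethers.

Step 8
Reactants: 11 aldehyde; 12 methyl prop-2-ynoate
Product: 13 methyl (4R,6S,10E)-12-[(tert-butyldiphenylsilyl)oxy]-4-hydroxy-6,10-dimethyl-7-oxo-6-[(trimethylsilyl)oxy]dodec-10-en-2-ynoate
Conditions: Me2Zn, (S,S)-ProPhenol (20 mol %), Ph3P=O (40 mol %), toluene, 4 °C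
Reagents that add atoms: none
Why: Zinc–ProPhenol asymmetric alkynylation: the dinuclear zinc alkynylide adds to the Si face of the aldehyde under ligand control and sets the secondary carbinol (4R, the later C8), while the hindered α-silyloxy ketone is left alone.

Step 9
Reactants: 13 γ-hydroxy ynoate
Product: 15 methyl (2Z,4R,6S,10E)-12-[(tert-butyldiphenylsilyl)oxy]-4-hydroxy-2-(hydroxymethyl)-3-iodo-6,10-dimethyl-7-oxo-6-[(trimethylsilyl)oxy]dodeca-2,10-dienoate, via iodomagnesium allenolate 14 (not isolated)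
Conditions: MgI2, CH2O (monomeric, in THF), CH2Cl2, −40 to 0 °C
Reagents that add atoms: magnesium diiodide, [Mg+2].[I-].[I-]; formaldehyde, C=O
Why: MgI2 halo-aldol (β-iodo Morita–Baylis–Hillman reaction): iodide adds to the ynoate β-carbon and the magnesium allenolate is hydroxymethylated at the α-carbon by formaldehyde held on the magnesium bound to the C4 oxygen, which places CH2OH cis to C4 and iodine cis to the ester (2Z); the opposite isomer lactonises to an iodobutenolide and is removed on silica.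

Step 10
Reactants: 15 iodo diol
Product: 17 methyl (2Z,4R,6S,10E)-2-(acetoxymethyl)-12-[(tert-butyldiphenylsilyl)oxy]-3-iodo-6,10-dimethyl-4-(methacryloyloxy)-7-oxo-6-[(trimethylsilyl)oxy]dodeca-2,10-dienoate, via primary monoacetate 16 (not isolated)
Conditions: AcCl, 2,4,6-collidine, CH2Cl2, −78 °C; then methacryloyl chloride, iPr2NEt, 0 °C to rt
Reagents that add atoms: acetyl chloride, CC(=O)Cl; methacryloyl chloride, CC(=C)C(Cl)=O
Why: Sequential chemoselective acylation: acetyl chloride/collidine at −78 °C takes only the primary allylic hydroxyl, and the acid chloride with a non-nucleophilic amine then esterifies the secondary C4 hydroxyl, no nucleophilic catalyst being used because of the β-iodo enoate.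

Step 11
Reactants: 17 bis-silyl ether
Product: 18 methyl (2Z,4R,6S,10E)-2-(acetoxymethyl)-6,12-dihydroxy-3-iodo-6,10-dimethyl-4-(methacryloyloxy)-7-oxododeca-2,10-dienoate
Conditions: HF·pyridine, pyridine, THF, 0 °C to rt
Reagents that add atoms: none
Why: Fluoride cleaves both silyl ethers (Si–F bond formation) while the three esters, the alkenyl iodide and the ketone are inert to buffered HF.

Step 12
Reactants: 18 allylic alcohol
Product: 19 methyl (2Z,4R,6S)-2-(acetoxymethyl)-6-hydroxy-9-[(2R,3R)-3-(hydroxymethyl)-2-methyloxiran-2-yl]-3-iodo-6-methyl-4-(methacryloyloxy)-7-oxonon-2-enoate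
Conditions: Ti(OiPr)4 (cat.), D-(−)-diethyl tartrate (cat.), tBuOOH, 4 Å MS, CH2Cl2, −20 °C
Reagents that add atoms: tert-butyl hydroperoxide, CC(C)(C)OO
Why: Sharpless asymmetric epoxidation: the titanium–D-tartrate complex delivers oxygen to one face of the E allylic alcohol irrespective of the remote centres and sets the quaternary C4 (2R,3R oxirane), the electron-poor alkenes being unreactive.

Step 13
Reactants: 19 epoxy alcohol
Product: 20 methyl (2Z,4R,6S)-2-(acetoxymethyl)-9-[(2R,3S)-3-formyl-2-methyloxiran-2-yl]-6-hydroxy-3-iodo-6-methyl-4-(methacryloyloxy)-7-oxonon-2-enoate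
Conditions: TEMPO (cat.), PhI(OAc)2, CH2Cl2, rt
Reagents that add atoms: none
Why: Oxoammonium oxidation of the primary alcohol stops at the aldehyde and is mild enough for an epoxy aldehyde; the tertiary alcohol cannot react.

Step 14
Reactants: 20 epoxy aldehyde alkenyl iodide
Product: 22 (4R,5R,8R,10S)-13-acetoxy-4,5-epoxy-10-hydroxy-8-(methacryloyloxy)-1-oxogermacr-7(11)-en-6,12-olide (C6 epimers), via ring-closed hydroxy ester 21 (not isolated)
Conditions: CrCl2 (excess), NiCl2 (cat.), DMSO/THF, 2 mM, rt, slow addition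
Reagents that add atoms: none
Why: Nozaki–Hiyama–Kishi alkenyl iodide–aldehyde coupling used as macrocyclisation: nickel inserts into the C–I bond, the alkenyl group passes to chromium and adds only to the aldehyde, closing the ten-membered ring at C6–C7, and the new chromium alkoxide, held cis to the methyl ester, lactonises in the flask; the C6 configuration is left open because C6 becomes sp2 in step 15.

Step 15
Reactants: 22 epoxy keto lactone
Product: 25 (4R,5E,8R,10S)-13-acetoxy-1,4-epoxy-10-hydroxy-8-(methacryloyloxy)germacra-1,5,7(11)-trien-6,12-olide (CNP0394509.1), via C4 hydroxy dienolide 23 (not isolated), via C1 hemiketal 24 (not isolated)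
Conditions: DBU (0.3 equiv), Bu4NOAc (0.3 equiv), CH2Cl2, 0 °C to rt; then CSA (0.8 equiv), 4 Å MS, 35 °C
Reagents that add atoms: none
Why: Vinylogous E1cB epoxide opening, transannular hemiketalisation and dehydration (the glaucolide-to-hirsutinolide type of conversion): DBU removes the γ-proton at C6, the dienolate breaks the C5–O bond to give the C5=C6 dienolide and the C4 alkoxide with the C4–O bond (4R) untouched, this oxygen adds across the ring to the C1 ketone, and acid then ionises the hemiketal and loss of a C2 proton gives the enol ether; only the 5E geometry fits the bridged nine-membered ring.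

## Compound list

1 | 3-methylbut-2-en-1-ol (prenol) | CC(C)=CCO | starting material
2 | tert-butyl[(3-methylbut-2-en-1-yl)oxy]diphenylsilane | CC(C)=CCO[Si](c1ccccc1)(c1ccccc1)C(C)(C)C | intermediate
3 | (2E)-4-[(tert-butyldiphenylsilyl)oxy]-2-methylbut-2-en-1-ol | C/C(CO)=C\CO[Si](c1ccccc1)(c1ccccc1)C(C)(C)C | intermediate
4 | {[(2E)-4-bromo-3-methylbut-2-en-1-yl]oxy}(tert-butyl)diphenylsilane | C/C(CBr)=C\CO[Si](c1ccccc1)(c1ccccc1)C(C)(C)C | intermediate
5 | 3,3-dimethoxybutan-2-one | CC(=O)C(C)(OC)OC | starting material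
6 | (6E)-8-[(tert-butyldiphenylsilyl)oxy]-2,2-dimethoxy-6-methyloct-6-en-3-one | CC(OC)(OC)C(=O)CC/C(C)=C/CO[Si](c1ccccc1)(c1ccccc1)C(C)(C)C | intermediate (not isolated)
7 | (6E)-8-[(tert-butyldiphenylsilyl)oxy]-6-methyloct-6-ene-2,3-dione | CC(=O)C(=O)CC/C(C)=C/CO[Si](c1ccccc1)(c1ccccc1)C(C)(C)C | intermediate
8 | S-ethyl ethanethioate | CCSC(C)=O | starting material
9 | {[1-(ethylsulfanyl)ethenyl]oxy}trimethylsilane | C=C(SCC)O[Si](C)(C)C | intermediate
10 | S-ethyl (3S,7E)-9-[(tert-butyldiphenylsilyl)oxy]-3,7-dimethyl-4-oxo-3-[(trimethylsilyl)oxy]non-7-enethioate | CCSC(=O)C[C@](C)(O[Si](C)(C)C)C(=O)CC/C(C)=C/CO[Si](c1ccccc1)(c1ccccc1)C(C)(C)C | intermediate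
11 | (3S,7E)-9-[(tert-butyldiphenylsilyl)oxy]-3,7-dimethyl-4-oxo-3-[(trimethylsilyl)oxy]non-7-enal | O=CC[C@](C)(O[Si](C)(C)C)C(=O)CC/C(C)=C/CO[Si](c1ccccc1)(c1ccccc1)C(C)(C)C | intermediate
12 | methyl prop-2-ynoate | C#CC(=O)OC | starting material
13 | methyl (4R,6S,10E)-12-[(tert-butyldiphenylsilyl)oxy]-4-hydroxy-6,10-dimethyl-7-oxo-6-[(trimethylsilyl)oxy]dodec-10-en-2-ynoate | COC(=O)C#C[C@H](O)C[C@](C)(O[Si](C)(C)C)C(=O)CC/C(C)=C/CO[Si](c1ccccc1)(c1ccccc1)C(C)(C)C | intermediate
14 | iodomagnesium β-iodo allenolate formed from 13 | COC(O[Mg]I)=C=C(I)[C@H](O)C[C@](C)(O[Si](C)(C)C)C(=O)CC/C(C)=C/CO[Si](c1ccccc1)(c1ccccc1)C(C)(C)C | intermediate (not isolated)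
15 | methyl (2Z,4R,6S,10E)-12-[(tert-butyldiphenylsilyl)oxy]-4-hydroxy-2-(hydroxymethyl)-3-iodo-6,10-dimethyl-7-oxo-6-[(trimethylsilyl)oxy]dodeca-2,10-dienoate | COC(=O)/C(CO)=C(\I)[C@H](O)C[C@](C)(O[Si](C)(C)C)C(=O)CC/C(C)=C/CO[Si](c1ccccc1)(c1ccccc1)C(C)(C)C | intermediate
16 | methyl (2Z,4R,6S,10E)-2-(acetoxymethyl)-12-[(tert-butyldiphenylsilyl)oxy]-4-hydroxy-3-iodo-6,10-dimethyl-7-oxo-6-[(trimethylsilyl)oxy]dodeca-2,10-dienoate | COC(=O)/C(COC(C)=O)=C(\I)[C@H](O)C[C@](C)(O[Si](C)(C)C)C(=O)CC/C(C)=C/CO[Si](c1ccccc1)(c1ccccc1)C(C)(C)C | intermediate (not isolated)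
17 | methyl (2Z,4R,6S,10E)-2-(acetoxymethyl)-12-[(tert-butyldiphenylsilyl)oxy]-3-iodo-6,10-dimethyl-4-(methacryloyloxy)-7-oxo-6-[(trimethylsilyl)oxy]dodeca-2,10-dienoate | COC(=O)/C(COC(C)=O)=C(\I)[C@H](OC(=O)C(C)=C)C[C@](C)(O[Si](C)(C)C)C(=O)CC/C(C)=C/CO[Si](c1ccccc1)(c1ccccc1)C(C)(C)C | intermediate
18 | methyl (2Z,4R,6S,10E)-2-(acetoxymethyl)-6,12-dihydroxy-3-iodo-6,10-dimethyl-4-(methacryloyloxy)-7-oxododeca-2,10-dienoate | COC(=O)/C(COC(C)=O)=C(\I)[C@H](OC(=O)C(C)=C)C[C@](C)(O)C(=O)CC/C(C)=C/CO | intermediate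
19 | methyl (2Z,4R,6S)-2-(acetoxymethyl)-6-hydroxy-9-[(2R,3R)-3-(hydroxymethyl)-2-methyloxiran-2-yl]-3-iodo-6-methyl-4-(methacryloyloxy)-7-oxonon-2-enoate | COC(=O)/C(COC(C)=O)=C(\I)[C@H](OC(=O)C(C)=C)C[C@](C)(O)C(=O)CC[C@@]1(C)O[C@@H]1CO | intermediate
20 | methyl (2Z,4R,6S)-2-(acetoxymethyl)-9-[(2R,3S)-3-formyl-2-methyloxiran-2-yl]-6-hydroxy-3-iodo-6-methyl-4-(methacryloyloxy)-7-oxonon-2-enoate | COC(=O)/C(COC(C)=O)=C(\I)[C@H](OC(=O)C(C)=C)C[C@](C)(O)C(=O)CC[C@@]1(C)O[C@@H]1C=O | intermediate
21 | ring-closed ten-membered hydroxy ester (chromium alkoxide in the flask; C6 carbinol epimers; C6 cis to CO2Me on the C7=C11 alkene) | C=C(C)C(=O)O[C@@H]1C[C@](C)(O)C(=O)CC[C@@]2(C)O[C@@H]2C(O)/C1=C(/COC(C)=O)C(=O)OC | intermediate (not isolated)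
22 | (4R,5R,8R,10S)-13-acetoxy-4,5-epoxy-10-hydroxy-8-(methacryloyloxy)-1-oxogermacr-7(11)-en-6,12-olide (C6 epimers) | C=C(C)C(=O)O[C@@H]1C[C@](C)(O)C(=O)CC[C@@]2(C)O[C@@H]2C2OC(=O)C(COC(C)=O)=C12 | intermediate
23 | (4R,5E,8R,10S)-13-acetoxy-4,10-dihydroxy-8-(methacryloyloxy)-1-oxogermacra-5,7(11)-dien-6,12-olide | C=C(C)C(=O)O[C@@H]1C[C@](C)(O)C(=O)CC[C@@](C)(O)/C=C2/OC(=O)C(COC(C)=O)=C21 | intermediate (not isolated)
24 | (1S,4R,5E,8R,10S)-13-acetoxy-1,4-epoxy-1,10-dihydroxy-8-(methacryloyloxy)germacra-5,7(11)-dien-6,12-olide | C=C(C)C(=O)O[C@@H]1C[C@](C)(O)[C@]2(O)CC[C@](C)(/C=C3/OC(=O)C(COC(C)=O)=C31)O2 | intermediate (not isolated)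
25 | (4R,5E,8R,10S)-13-acetoxy-1,4-epoxy-10-hydroxy-8-(methacryloyloxy)germacra-1,5,7(11)-trien-6,12-olide (CNP0394509.1) | C=C(C)C(=O)O[C@@H]1C[C@](C)(O)C2=CC[C@](C)(/C=C3/OC(=O)C(COC(C)=O)=C31)O2 | target

## Step count and weak points

Total steps: 15. Longest linear sequence: 14 (steps 1–4 and 6–15; step 5 is the side branch).

The three steps most likely to fail:

Step 14 (ring closure). A ten-membered ring has to be closed by a tetrasubstituted alkenyl metal on an α,β-epoxy aldehyde; medium-ring strain, reduction of the epoxy aldehyde by divalent chromium and plain loss of iodine are the likely losses. Fallback, setting out from 18 and coming back at 22: MnO2 in CH2Cl2 oxidises the allylic alcohol to the methyl (2Z,4R,6S,10E)-2-(acetoxymethyl)-6-hydroxy-3-iodo-6,10-dimethyl-4-(methacryloyloxy)-7,12-dioxododeca-2,10-dienoate enal F3. The same NiCl2/CrCl2 closure on this sturdier aldehyde gives the macrocyclic dienolide F4, which carries the C4=C5 alkene in place of the epoxide. DMDO in acetone at −20 °C then epoxidises the only electron-rich alkene from the outer face of the ring to give 22. In this variant C4 rests on macrocyclic control instead of the tartrate, so the epoxide diastereomer must be checked before going on.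

Step 9 (iodo-aldol). The geometry of the tetrasubstituted alkene depends on formaldehyde entering from the C4 side. A bulky β-substituent can steer the electrophile to the iodine side, and the allenolate can also add to the C7 ketone of the chain. Fallback, setting out from 13 and coming back at 15: acetic formic anhydride and pyridine at 0 °C convert the C4 hydroxyl into the formate ester F1. MgI2 in CH2Cl2 then adds iodide to the ynoate, and the allenolate attacks the tethered formate through a five-membered transition state, so the transferred formyl carbon can only end cis to C4 and iodine cis to the ester. This anionic O-to-C formyl shift is unprecedented in this form but geometrically forced. It gives the cyclic lactol F2, which is reduced in the same flask with NaBH4 in MeOH at −78 °C to diol 15.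

Step 15 (cascade). The dienolate can expel the C13 acetate instead of opening the epoxide, and the acid-driven dehydration of the hemiketal next to a free tertiary alcohol may stall or rearrange. Fallback, setting out from 22 and coming back at 25: DBU as before, then MeOH, PPTS and 4 Å MS trap hemiketal 24 as the 1-O-methyl ketal F5. TMSOTf/iPr2NEt at −78 °C ionises the ketal and removes a C2 proton (ketal-to-enol-ether elimination), silylating O10 on the way, to give the 10-O-trimethylsilyl enol ether F6. Buffered HF·pyridine frees O10 and gives 25.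

## Further compounds

F1 | step 9 | methyl (4R,6S,10E)-12-[(tert-butyldiphenylsilyl)oxy]-4-(formyloxy)-6,10-dimethyl-7-oxo-6-[(trimethylsilyl)oxy]dodec-10-en-2-ynoate | COC(=O)C#C[C@H](OC=O)C[C@](C)(O[Si](C)(C)C)C(=O)CC/C(C)=C/CO[Si](c1ccccc1)(c1ccccc1)C(C)(C)C
F2 | step 9 | methyl (5R)-5-{(2S,6E)-8-[(tert-butyldiphenylsilyl)oxy]-2,6-dimethyl-3-oxo-2-[(trimethylsilyl)oxy]oct-6-en-1-yl}-2-hydroxy-4-iodo-2,5-dihydrofuran-3-carboxylate (lactol, anomers) | COC(=O)C1=C(I)[C@@H](C[C@](C)(O[Si](C)(C)C)C(=O)CC/C(C)=C/CO[Si](c2ccccc2)(c2ccccc2)C(C)(C)C)OC1O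
F3 | step 14 | methyl (2Z,4R,6S,10E)-2-(acetoxymethyl)-6-hydroxy-3-iodo-6,10-dimethyl-4-(methacryloyloxy)-7,12-dioxododeca-2,10-dienoate | COC(=O)/C(COC(C)=O)=C(\I)[C@H](OC(=O)C(C)=C)C[C@](C)(O)C(=O)CC/C(C)=C/C=O
F4 | step 14 | (4E,8R,10S)-13-acetoxy-10-hydroxy-8-(methacryloyloxy)-1-oxogermacra-4,7(11)-dien-6,12-olide (C6 epimers) | C=C(C)C(=O)O[C@@H]1C[C@](C)(O)C(=O)CC/C(C)=C/C2OC(=O)C(COC(C)=O)=C12
F5 | step 15 | (1S,4R,5E,8R,10S)-13-acetoxy-1,4-epoxy-10-hydroxy-1-methoxy-8-(methacryloyloxy)germacra-5,7(11)-dien-6,12-olide | C=C(C)C(=O)O[C@@H]1C[C@](C)(O)[C@]2(OC)CC[C@](C)(/C=C3/OC(=O)C(COC(C)=O)=C31)O2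
F6 | step 15 | (4R,5E,8R,10S)-13-acetoxy-1,4-epoxy-8-(methacryloyloxy)-10-[(trimethylsilyl)oxy]germacra-1,5,7(11)-trien-6,12-olide | C=C(C)C(=O)O[C@@H]1C[C@](C)(O[Si](C)(C)C)C2=CC[C@](C)(/C=C3/OC(=O)C(COC(C)=O)=C31)O2
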